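**Retrosynthetic overview**

1. Target 42 (eunicellane numbering C1–C20). The feature used is the cyclohexane ring C1–C10–C11–C12–C13–C14, cis-fused to the tetrahydrofuran (C1, C2, O, C9, C10): C10–C11–C12 maps onto the α-carbon, carbonyl and α′-carbon of a methyl ketone, C13–C14–C1 (C14 bearing the C15 branch) onto a 2-(acyloxymethyl)acrylate 1,3-dielectrophile, and the C2–O–C9 ether ties the two three-carbon units together.
2. Key disconnection: C1–C10 and C12–C13 are formed in one Lewis-base-relayed SN2′/Michael [3+3] annulation of the Morita–Baylis–Hillman acetate 23 on a cis-2,9-disubstituted oxonene; it closes the tetrahydrofuran, then the cyclohexanone, and sets C1, C10 and C14.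
3. Before it: oxonene 20 by ring-closing metathesis (C6=C7) of an acyclic ether built from (S)-epichlorohydrin (C9), an Evans glycolate aldol (C2) and a chelation-controlled Grignard addition (C3).
4. After it: C11 ketone → enol triflate → methyl (C11=C12); C14 ester → isopropenyl → hydroboration (C15) → oxepane by triflate etherification (C3–O–C16); osmylation (C11, C12), octanoylation, and a reductive allylic transposition that gives the C7 exocyclic methylene.
5. Ring order: oxonene → tetrahydrofuran and cyclohexane (same step) → oxepane.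

Key step: step 17

Remark: the carbinol configuration created in step 15 is lost in step 17 and is left undefined; the oxonene C6=C7 bond is ring-cis (E by CIP priorities).

Step 1
Reactants: 1 (S)-epichlorohydrin; 2 2-bromoprop-2-en-1-ol
Product: 4 (4S)-5-chloro-2-methylidenepentane-1,4-diol, via dilithio reagent 3 (not isolated)
Conditions: 2, t-BuLi (3 equiv), Et2O, −78 → 0 °C; then CuI (0.2 equiv), 1, THF, −40 → 0 °C
Reagents that add atoms: none
Why: Bromine–lithium exchange on the lithium alkoxide of 2 gives the 2-lithioallyl alkoxide 3, whose copper-catalysed addition opens the epoxide of 1 at the unsubstituted carbon (vinyl organometallic epoxide opening), so the C9 carbinol centre is taken unchanged from 1.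

Step 2
Reactants: 4 (4S)-5-chloro-2-methylidenepentane-1,4-diol
Product: 5 (2S)-5-(tert-butyldiphenylsilyloxy)-1-chloro-4-methylidenepentan-2-ol
Conditions: t-BuPh2SiCl, imidazole, CH2Cl2, 0 °C
Reagents that add atoms: tert-butyl(chloro)diphenylsilane CC(C)(C)[Si](Cl)(c1ccccc1)c1ccccc1
Why: Silyl ether formation should occur at the primary allylic hydroxyl and leave the more hindered secondary chlorohydrin hydroxyl free.

Step 3
Reactants: 5 (2S)-5-(tert-butyldiphenylsilyloxy)-1-chloro-4-methylidenepentan-2-ol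
Product: 7 (4R)-1-(tert-butyldiphenylsilyloxy)-2-methylidenehept-6-yn-4-ol, via epoxide 6 (not isolated)
Conditions: LiC≡CH·H2NCH2CH2NH2 (3 equiv), DMSO, 0 → 23 °C
Reagents that add atoms: lithium acetylide–ethylenediamine complex [Li]C#C.NCCN
Why: The alkoxide closes to epoxide 6 and the acetylide opens it at the terminal carbon (epoxide alkynylation); the C–O bond at C9 is never broken, and the descriptor changes to R only through CIP priorities.

Step 4
Reactants: 7 (4R)-1-(tert-butyldiphenylsilyloxy)-2-methylidenehept-6-yn-4-ol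
Product: 8 2-{[(4R)-1-(tert-butyldiphenylsilyloxy)-2-methylidenehept-6-yn-4-yl]oxy}acetic acid
Conditions: NaH (3 equiv), BrCH2CO2H, THF, 0 → 23 °C; then aqueous HCl
Reagents that add atoms: bromoacetic acid OC(=O)CBr
Why: Williamson etherification of the sodium alkoxide with sodium bromoacetate places the glycolate unit (C2) on the C9 oxygen without touching the stereocentre.

Step 5
Reactants: 8 2-{[(4R)-1-(tert-butyldiphenylsilyloxy)-2-methylidenehept-6-yn-4-yl]oxy}acetic acid; 9 (R)-4-benzyl-1,3-oxazolidin-2-one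
Product: 12 (R)-4-benzyl-3-(2-{[(4R)-1-(tert-butyldiphenylsilyloxy)-2-methylidenehept-6-yn-4-yl]oxy}acetyl)oxazolidin-2-one, via mixed pivalic anhydride 10 (not isolated), via lithiated oxazolidinone 11 (not isolated)
Conditions: t-BuCOCl, Et3N, THF, −78 → 0 °C; then 9, n-BuLi, THF, −78 °C
Reagents that add atoms: none
Why: N-Acylation of the lithiated oxazolidinone by the mixed anhydride is the standard route to N-glycolyl imides.

Step 6
Reactants: 12 N-glycolyl imide
Product: 13 syn-aldol imide (R)-4-benzyl-3-[(2R,3S)-3-hydroxy-2-{[(4R)-1-(tert-butyldiphenylsilyloxy)-2-methylidenehept-6-yn-4-yl]oxy}butanoyl]oxazolidin-2-one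
Conditions: n-Bu2BOTf, i-Pr2NEt, CH2Cl2, 0 °C; CH3CHO, −78 → 0 °C; then pH 7 buffer, MeOH, H2O2
Reagents that add atoms: acetaldehyde CC=O
Why: Evans syn-aldol reaction of the Z-boron enolate through a closed chair transition state, in which the (R)-benzyl auxiliary directs acetaldehyde to the enolate face that gives the target configuration at C2 (the C3 carbinol is removed in step 9).

Step 7
Reactants: 13 syn-aldol imide
Product: 14 (2S,3S)-2-{[(4R)-1-(tert-butyldiphenylsilyloxy)-2-methylidenehept-6-yn-4-yl]oxy}butane-1,3-diol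
Conditions: LiBH4, MeOH (1 equiv), THF, 0 °C
Reagents that add atoms: none
Why: Reductive cleavage of the imide releases the C1 primary alcohol and the auxiliary without epimerising C2.

Step 8
Reactants: 14 diol
Product: 15 (2S,3S)-3-{[(4R)-1-(tert-butyldiphenylsilyloxy)-2-methylidenehept-6-yn-4-yl]oxy}-4-(triethylsilyloxy)butan-2-ol
Conditions: Et3SiCl (1.05 equiv), imidazole, CH2Cl2, −78 → −40 °C
Reagents that add atoms: chlorotriethylsilane CC[Si](Cl)(CC)CC
Why: Silylation should be selective for the primary over the secondary hydroxyl on steric grounds.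

Step 9
Reactants: 15 mono-silyl ether
Product: 16 (3S)-3-{[(4R)-1-(tert-butyldiphenylsilyloxy)-2-methylidenehept-6-yn-4-yl]oxy}-4-(triethylsilyloxy)butan-2-one
Conditions: Dess–Martin periodinane, NaHCO3, CH2Cl2, 23 °C
Reagents that add atoms: none
Why: Dess–Martin oxidation converts the secondary alcohol into the C3 methyl ketone under buffered conditions that should not epimerise C2.

Step 10
Reactants: 16 methyl ketone
Product: 17 (2S,3S)-2-{[(4R)-1-(tert-butyldiphenylsilyloxy)-2-methylidenehept-6-yn-4-yl]oxy}-3-methyl-1-(triethylsilyloxy)hept-6-en-3-ol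
Conditions: CH2=CHCH2CH2MgBr (3 equiv), CH2Cl2–Et2O, −78 °C
Reagents that add atoms: but-3-enylmagnesium bromide C=CCC[Mg]Br
Why: Cram-chelate-controlled Grignard addition, in which magnesium bridges the ketone and the C2 ether oxygen and the nucleophile enters anti to the C1 branch, should set the C3 tertiary carbinol as in the target (one equivalent is consumed by the alkyne C–H).

Step 11
Reactants: 17 tertiary alcohol
Product: 18 bis(triethylsilyl) ether of 17 (C1–OSiEt3 and C3–OSiEt3)
Conditions: Et3SiOTf, 2,6-lutidine, CH2Cl2, −78 → 0 °C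
Reagents that add atoms: triethylsilyl triflate CC[Si](CC)(CC)OS(=O)(=O)C(F)(F)F
Why: Silyl triflate silylation protects the tertiary C3 oxygen, which would otherwise attack the allylic electrophile in step 17.

Step 12
Reactants: 18 bis(triethylsilyl) ether
Product: 19 acyclic C11 methyl ketone (the prop-2-ynyl group on C9 hydrated to a 2-oxopropyl group)
Conditions: Ph3PAuNTf2 (2 mol %), H2O (5 equiv), 1,4-dioxane, 60 °C
Reagents that add atoms: water O
Why: Gold-catalysed Markovnikov hydration of the terminal alkyne gives the methyl ketone and leaves alkenes and silyl ethers untouched.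

Step 13
Reactants: 19 acyclic methyl ketone
Product: 20 oxonene: cyclic ether O–C2–C3–C4–C5–C6=C7–C8–C9 with C2–CH2OSiEt3, C3(CH3)(OSiEt3), C7–CH2OSi(t-Bu)Ph2 and C9–CH2C(O)CH3 (C2, C3, C9 as in 42)
Conditions: second-generation Grubbs catalyst (10 mol %), CH2Cl2 (1 mM), 40 °C
Reagents that add atoms: none
Why: Ring-closing metathesis between the monosubstituted and the 1,1-disubstituted alkene forms the nine-membered ring with a ring-cis trisubstituted C6=C7 bond, the two ether α-branches favouring the folded conformer (a reaction type with close precedent for 2,9-disubstituted oxonenes).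

Step 14
Reactants: 20 oxonene
Product: 21 oxonene aldehyde (C1 = CHO on C2; other groups as in 20)
Conditions: (COCl)2, DMSO, CH2Cl2, −78 → −30 °C; then Et3N
Reagents that add atoms: none
Why: Under Swern conditions a primary triethylsilyl ether is cleaved and oxidised directly to the aldehyde, while the tertiary silyl ether and the ketone should survive.

Step 15
Reactants: 21 oxonene aldehyde
Product: 22 Morita–Baylis–Hillman-type alcohol (C2–CH(OH)–C(=CH2)–CO2Me; carbinol epimers)
Conditions: i-Bu2AlH, HMPA, THF, 0 °C, HC≡CCO2Me (slight excess); then 21, 0 °C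
Reagents that add atoms: methyl propiolate C#CC(=O)OC
Why: Conjugate hydroalumination of methyl propiolate gives an α-aluminoacrylate that adds to the aldehyde faster than to the ketone and avoids basic conditions that could epimerise C2; the new carbinol centre is of no consequence.

Step 16
Reactants: 22 allylic alcohol
Product: 23 Morita–Baylis–Hillman acetate (C2–CH(OAc)–C(=CH2)–CO2Me)
Conditions: Ac2O, pyridine, DMAP (cat.), CH2Cl2, 0 → 23 °C
Reagents that add atoms: acetic anhydride CC(=O)OC(C)=O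
Why: Acetylation of the secondary allylic alcohol installs the leaving group for the annulation.

Step 17
Reactants: 23 Morita–Baylis–Hillman acetate
Product: 26 tricyclic keto ester (oxonene, tetrahydrofuran and cyclohexanone; C11 ketone, C14–CO2Me; C1, C2, C3, C9, C10, C14 as in 42), via allylammonium acetate 24 (not isolated), via tetrahydrofuran acrylate 25 (not isolated)
Conditions: DABCO (0.2 equiv), Cs2CO3 (2.5 equiv), MeCN (0.01 M), 0 → 40 °C; then NaOMe (0.3 equiv), MeOH, 23 °C
Reagents that add atoms: none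
Why: Proposed new method: DABCO adds SN2′ to the acetate to give allylammonium 24, the C10 enolate of the methyl ketone attacks C1 (SN2′) to form C1–C10 and release DABCO, and the C12 enolate of 25 then adds to C13 of the regenerated acrylate to form C12–C13, the ester enolate being protonated at C14; the closest known reactions are Lewis-base-catalysed allylic alkylations of Morita–Baylis–Hillman acetates and the intermolecular SN2′/Michael [3+3] α,α′-annulation of ketone enolates or enamines with 2-(halomethyl)acrylates, here made intramolecular through the C2–O–C9 ether. The tetrahydrofuran closes by a 5-exo-trig (enolexo) attack and the cyclohexanone by a 6-endo-trig (enolendo) Michael addition. C1 and C10 are controlled by the cis-2,9-disubstituted oxonene, which forces both new substituents to the exo face of the emerging oxabicycle (anti to the six-carbon bridge, trans to C3 and C8) and hence cis to each other, and C10 can also equilibrate as a ketone α-centre; C14 is set under thermodynamic control (NaOMe), expected to place the ester equatorial and trans to the C1–C2 bond. The step needs C10 rather than C12 to react first and attack at C1 rather than C13, which ring size should secure (five-membered against seven-membered ring in either alternative), and it needs capture of the C10 enolate to outrun β-elimination of the C9–O bond, which the strongly electrophilic ammonium acceptor held five atoms away should secure.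

Step 18
Reactants: 26 tricyclic keto ester
Product: 27 C11–C12 enol triflate
Conditions: KN(SiMe3)2, THF, −78 °C; then PhNTf2
Reagents that add atoms: N-phenylbis(trifluoromethanesulfonimide) O=S(=O)(N(c1ccccc1)S(=O)(=O)C(F)(F)F)C(F)(F)F
Why: Kinetic deprotonation at the less hindered C12 methylene (not at the C10 or C14 methines) and O-triflation should give the C11=C12 enol triflate regioselectively.

Step 19
Reactants: 27 enol triflate
Product: 28 C11-methyl cyclohexene ester (C11(CH3)=C12, C14–CO2Me)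
Conditions: Me2CuLi (3 equiv), THF, −20 °C
Reagents that add atoms: lithium dimethylcuprate [Li+].C[Cu-]C
Why: Cuprate coupling of the enol triflate installs the C11 methyl group with the double bond fixed at C11=C12; the ester is inert at this temperature.

Step 20
Reactants: 28 cyclohexene ester
Product: 29 Weinreb amide (C14–C(O)N(OMe)Me)
Conditions: MeNH(OMe)·HCl, i-PrMgCl, THF, −20 → 0 °C
Reagents that add atoms: N,O-dimethylhydroxylamine hydrochloride CNOC.Cl
Why: Aminolysis of the methyl ester by the chloromagnesium amide gives the Weinreb amide.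

Step 21
Reactants: 29 Weinreb amide
Product: 31 C15 methyl ketone with free C3 hydroxyl, via silylated methyl ketone 30 (not isolated)
Conditions: MeMgBr, THF, 0 °C; then 1 M HCl, THF, 23 °C
Reagents that add atoms: methylmagnesium bromide C[Mg]Br
Why: Weinreb ketone synthesis stops at the methyl ketone through the stable chelate, and the acidic work-up removes the tertiary triethylsilyl group and lets C14 settle in the equatorial configuration.

Step 22
Reactants: 31 methyl ketone
Product: 32 isopropenyl compound (C15=C16 on C14)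
Conditions: Ph3PCH3Br, KOt-Bu, THF, 0 → 23 °C
Reagents that add atoms: methyltriphenylphosphonium bromide C[P+](c1ccccc1)(c1ccccc1)c1ccccc1.[Br-]
Why: Wittig methylenation converts the ketone into the 1,1-disubstituted alkene needed for hydroboration.

Step 23
Reactants: 32 isopropenyl compound
Product: 34 diol with C16 primary hydroxyl and C3 tertiary hydroxyl (C15 as in 42), via alkylborane 33 (not isolated)
Conditions: 9-BBN (3 equiv), THF, 0 → 23 °C; then NaOH, H2O2
Reagents that add atoms: hydrogen peroxide OO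
Why: 9-BBN should react only with the 1,1-disubstituted alkene, and with the C14–H bond eclipsing the alkene the borane should approach anti to the more substituted C1 branch, which gives the C15 configuration of the target (substrate-controlled hydroboration).

Step 24
Reactants: 34 diol
Product: 36 oxepane tetracycle (C3–O–C16 closed; C11=C12 and C6=C7 alkenes, C19–OSi(t-Bu)Ph2), via primary triflate 35 (not isolated)
Conditions: Tf2O, 2,6-lutidine, CH2Cl2, −78 → 0 °C
Reagents that add atoms: none
Why: Selective triflation of the primary alcohol and intramolecular displacement by the C3 tertiary hydroxyl (7-exo-tet etherification) should close the oxepane.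

Step 25
Reactants: 36 oxepane tetracycle
Product: 37 C11,C12-cis-diol
Conditions: OsO4 (5 mol %), N-methylmorpholine N-oxide, acetone–H2O, 0 °C
Reagents that add atoms: N-methylmorpholine N-oxide C[N+]1([O-])CCOCC1; water O
Why: Osmium-catalysed syn-dihydroxylation should attack C11=C12 from the convex face of the cis-fused bicycle (the face of H1 and H10), giving both hydroxyls as in the target, while the oxonene alkene is deactivated by its allylic silyloxy group and shielded by the silyl group.

Step 26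
Reactants: 37 diol
Product: 38 C12 octanoate
Conditions: C7H15COCl, pyridine, DMAP (cat.), CH2Cl2, 0 °C
Reagents that add atoms: octanoyl chloride CCCCCCCC(Cl)=O
Why: Acylation should take place at the secondary C12 hydroxyl and not at the tertiary C11 hydroxyl.

Step 27
Reactants: 38 silyl ether octanoate
Product: 39 primary allylic alcohol (C19–OH on the C6=C7 alkene)
Conditions: Bu4NF, AcOH, THF, 23 °C
Reagents that add atoms: none
Why: Buffered fluoride cleaves the silyl ether without touching the ester.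

Step 28
Reactants: 39 allylic alcohol
Product: 42 CNP0286133.1 (target), via sulfonylhydrazine 40 (not isolated), via allylic diazene 41 (not isolated)
Conditions: 2-O2NC6H4SO2NHNH2, PPh3, DEAD, N-methylmorpholine, −30 → 23 °C
Reagents that add atoms: none
Why: Mitsunobu displacement of the primary allylic alcohol gives the sulfonylhydrazine, which loses sulfinic acid to the monoalkyl diazene, and retro-ene loss of N2 delivers hydrogen to C6 and moves the double bond to the exocyclic C7=C19 position (reductive 1,3-transposition of an allylic alcohol).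

**Compound list**

1 | (S)-epichlorohydrin | ClC[C@@H]1CO1 | starting material
2 | 2-bromoprop-2-en-1-ol | OCC(Br)=C | starting material
3 | lithium 2-lithioprop-2-en-1-olate | [Li]OCC([Li])=C | intermediate
4 | (4S)-5-chloro-2-methylidenepentane-1,4-diol | O[C@H](CCl)CC(=C)CO | intermediate
5 | (2S)-5-(tert-butyldiphenylsilyloxy)-1-chloro-4-methylidenepentan-2-ol | O[C@H](CCl)CC(=C)CO[Si](c1ccccc1)(c1ccccc1)C(C)(C)C | intermediate
6 | (S)-tert-butyl{[2-(oxiran-2-ylmethyl)prop-2-en-1-yl]oxy}diphenylsilane | C=C(CO[Si](c1ccccc1)(c1ccccc1)C(C)(C)C)C[C@H]1CO1 | intermediate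
7 | (4R)-1-(tert-butyldiphenylsilyloxy)-2-methylidenehept-6-yn-4-ol | O[C@H](CC#C)CC(=C)CO[Si](c1ccccc1)(c1ccccc1)C(C)(C)C | intermediate
8 | 2-{[(4R)-1-(tert-butyldiphenylsilyloxy)-2-methylidenehept-6-yn-4-yl]oxy}acetic acid | OC(=O)CO[C@H](CC#C)CC(=C)CO[Si](c1ccccc1)(c1ccccc1)C(C)(C)C | intermediate
9 | (R)-4-benzyl-1,3-oxazolidin-2-one | O=C1OC[C@@H](Cc2ccccc2)N1 | starting material
10 | mixed anhydride of 8 with pivalic acid | CC(C)(C)C(=O)OC(=O)CO[C@H](CC#C)CC(=C)CO[Si](c1ccccc1)(c1ccccc1)C(C)(C)C | intermediate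
11 | N-lithio-(R)-4-benzyl-1,3-oxazolidin-2-one | [Li]N1C(=O)OC[C@H]1Cc1ccccc1 | intermediate
12 | N-glycolyl imide: (R)-4-benzyl-3-(2-{[(4R)-1-(tert-butyldiphenylsilyloxy)-2-methylidenehept-6-yn-4-yl]oxy}acetyl)oxazolidin-2-one | O=C(CO[C@H](CC#C)CC(=C)CO[Si](c1ccccc1)(c1ccccc1)C(C)(C)C)N1C(=O)OC[C@H]1Cc1ccccc1 | intermediate
13 | syn-aldol imide, (2R,3S) in the acyl chain | O=C([C@H](O[C@H](CC#C)CC(=C)CO[Si](c1ccccc1)(c1ccccc1)C(C)(C)C)[C@H](C)O)N1C(=O)OC[C@H]1Cc1ccccc1 | intermediate
14 | (2S,3S)-2-alkoxybutane-1,3-diol (alkoxy = the C9 ether residue of 7) | OC[C@H](O[C@H](CC#C)CC(=C)CO[Si](c1ccccc1)(c1ccccc1)C(C)(C)C)[C@H](C)O | intermediate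
15 | (2S,3S)-3-alkoxy-4-(triethylsilyloxy)butan-2-ol | CC[Si](CC)(CC)OC[C@H](O[C@H](CC#C)CC(=C)CO[Si](c1ccccc1)(c1ccccc1)C(C)(C)C)[C@H](C)O | intermediate
16 | (3S)-3-alkoxy-4-(triethylsilyloxy)butan-2-one (C3 methyl ketone) | CC[Si](CC)(CC)OC[C@H](O[C@H](CC#C)CC(=C)CO[Si](c1ccccc1)(c1ccccc1)C(C)(C)C)C(C)=O | intermediate
17 | (2S,3S)-2-alkoxy-3-methyl-1-(triethylsilyloxy)hept-6-en-3-ol | CC[Si](CC)(CC)OC[C@H](O[C@H](CC#C)CC(=C)CO[Si](c1ccccc1)(c1ccccc1)C(C)(C)C)[C@@](C)(O)CCC=C | intermediate
18 | bis(triethylsilyl) ether of 17 | CC[Si](CC)(CC)OC[C@H](O[C@H](CC#C)CC(=C)CO[Si](c1ccccc1)(c1ccccc1)C(C)(C)C)[C@@](C)(O[Si](CC)(CC)CC)CCC=C | intermediate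
19 | acyclic C11 methyl ketone (2-oxopropyl on C9) | CC[Si](CC)(CC)OC[C@H](O[C@H](CC(C)=O)CC(=C)CO[Si](c1ccccc1)(c1ccccc1)C(C)(C)C)[C@@](C)(O[Si](CC)(CC)CC)CCC=C | intermediate
20 | oxonene with C2–CH2OSiEt3, C3(CH3)(OSiEt3), C7–CH2OSi(t-Bu)Ph2, C9–CH2C(O)CH3, ring-cis C6=C7 | CC[Si](CC)(CC)OC[C@@H]1O[C@H](CC(C)=O)C/C(CO[Si](c2ccccc2)(c2ccccc2)C(C)(C)C)=C\CC[C@]1(C)O[Si](CC)(CC)CC | intermediate
21 | oxonene C1 aldehyde | O=C[C@@H]1O[C@H](CC(C)=O)C/C(CO[Si](c2ccccc2)(c2ccccc2)C(C)(C)C)=C\CC[C@]1(C)O[Si](CC)(CC)CC | intermediate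
22 | Morita–Baylis–Hillman alcohol (carbinol epimers) | COC(=O)C(=C)C(O)[C@@H]1O[C@H](CC(C)=O)C/C(CO[Si](c2ccccc2)(c2ccccc2)C(C)(C)C)=C\CC[C@]1(C)O[Si](CC)(CC)CC | intermediate
23 | Morita–Baylis–Hillman acetate | COC(=O)C(=C)C(OC(C)=O)[C@@H]1O[C@H](CC(C)=O)C/C(CO[Si](c2ccccc2)(c2ccccc2)C(C)(C)C)=C\CC[C@]1(C)O[Si](CC)(CC)CC | intermediate
24 | allylammonium acetate (DABCO on C13, C14=C1 enoate) | COC(=O)C(C[N+]12CCN(CC1)CC2)=C[C@@H]1O[C@H](CC(C)=O)C/C(CO[Si](c2ccccc2)(c2ccccc2)C(C)(C)C)=C\CC[C@]1(C)O[Si](CC)(CC)CC.CC(=O)[O-] | intermediate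
25 | tetrahydrofuran acrylate (C1–C10 formed; C10 acetyl, C1–C(=CH2)CO2Me) | COC(=O)C(=C)[C@@H]1[C@@H]2O[C@H]([C@@H]1C(C)=O)C/C(CO[Si](c3ccccc3)(c3ccccc3)C(C)(C)C)=C\CC[C@]2(C)O[Si](CC)(CC)CC | intermediate
26 | tricyclic keto ester (C11 ketone, C14–CO2Me) | COC(=O)[C@@H]1CCC(=O)[C@@H]2[C@H]1[C@@H]1O[C@H]2C/C(CO[Si](c3ccccc3)(c3ccccc3)C(C)(C)C)=C\CC[C@]1(C)O[Si](CC)(CC)CC | intermediate
27 | C11–C12 enol triflate | COC(=O)[C@@H]1CC=C(OS(=O)(=O)C(F)(F)F)[C@@H]2[C@H]1[C@@H]1O[C@H]2C/C(CO[Si](c3ccccc3)(c3ccccc3)C(C)(C)C)=C\CC[C@]1(C)O[Si](CC)(CC)CC | intermediate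
28 | C11-methyl cyclohexene ester | COC(=O)[C@@H]1CC=C(C)[C@@H]2[C@H]1[C@@H]1O[C@H]2C/C(CO[Si](c3ccccc3)(c3ccccc3)C(C)(C)C)=C\CC[C@]1(C)O[Si](CC)(CC)CC | intermediate
29 | Weinreb amide | CON(C)C(=O)[C@@H]1CC=C(C)[C@@H]2[C@H]1[C@@H]1O[C@H]2C/C(CO[Si](c3ccccc3)(c3ccccc3)C(C)(C)C)=C\CC[C@]1(C)O[Si](CC)(CC)CC | intermediate
30 | C15 methyl ketone, C3–OSiEt3 | CC(=O)[C@@H]1CC=C(C)[C@@H]2[C@H]1[C@@H]1O[C@H]2C/C(CO[Si](c3ccccc3)(c3ccccc3)C(C)(C)C)=C\CC[C@]1(C)O[Si](CC)(CC)CC | intermediate
31 | C15 methyl ketone, C3–OH | CC(=O)[C@@H]1CC=C(C)[C@@H]2[C@H]1[C@@H]1O[C@H]2C/C(CO[Si](c3ccccc3)(c3ccccc3)C(C)(C)C)=C\CC[C@]1(C)O | intermediate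
32 | isopropenyl compound | C=C(C)[C@@H]1CC=C(C)[C@@H]2[C@H]1[C@@H]1O[C@H]2C/C(CO[Si](c3ccccc3)(c3ccccc3)C(C)(C)C)=C\CC[C@]1(C)O | intermediate
33 | B-alkyl-9-borabicyclo[3.3.1]nonane (boron on C16) | C1CC2CCCC(C1)B2C[C@H](C)[C@@H]1CC=C(C)[C@@H]2[C@H]1[C@@H]1O[C@H]2C/C(CO[Si](c3ccccc3)(c3ccccc3)C(C)(C)C)=C\CC[C@]1(C)O | intermediate
34 | C16 primary alcohol / C3 tertiary alcohol | OC[C@H](C)[C@@H]1CC=C(C)[C@@H]2[C@H]1[C@@H]1O[C@H]2C/C(CO[Si](c3ccccc3)(c3ccccc3)C(C)(C)C)=C\CC[C@]1(C)O | intermediate
35 | C16 primary triflate | O=S(=O)(OC[C@H](C)[C@@H]1CC=C(C)[C@@H]2[C@H]1[C@@H]1O[C@H]2C/C(CO[Si](c3ccccc3)(c3ccccc3)C(C)(C)C)=C\CC[C@]1(C)O)C(F)(F)F | intermediate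
36 | oxepane tetracycle (C11=C12, C6=C7, C19–OSi(t-Bu)Ph2) | CC(C)(C)[Si](c1ccccc1)(c1ccccc1)OC/C1=C/CC[C@]2(C)OC[C@H](C)[C@@H]3CC=C(C)[C@@H]4[C@H]3[C@@H]2O[C@H]4C1 | intermediate
37 | C11,C12-cis-diol | CC(C)(C)[Si](c1ccccc1)(c1ccccc1)OC/C1=C/CC[C@]2(C)OC[C@H](C)[C@@H]3C[C@H](O)[C@](C)(O)[C@@H]4[C@H]3[C@@H]2O[C@H]4C1 | intermediate
38 | C12 octanoate, C19 silyl ether | CC(C)(C)[Si](c1ccccc1)(c1ccccc1)OC/C1=C/CC[C@]2(C)OC[C@H](C)[C@@H]3C[C@H](OC(=O)CCCCCCC)[C@](C)(O)[C@@H]4[C@H]3[C@@H]2O[C@H]4C1 | intermediate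
39 | C19 primary allylic alcohol | OC/C1=C/CC[C@]2(C)OC[C@H](C)[C@@H]3C[C@H](OC(=O)CCCCCCC)[C@](C)(O)[C@@H]4[C@H]3[C@@H]2O[C@H]4C1 | intermediate
40 | N-allyl-N-(2-nitrobenzenesulfonyl)hydrazine | NN(C/C1=C/CC[C@]2(C)OC[C@H](C)[C@@H]3C[C@H](OC(=O)CCCCCCC)[C@](C)(O)[C@@H]4[C@H]3[C@@H]2O[C@H]4C1)S(=O)(=O)c1ccccc1[N+](=O)[O-] | intermediate
41 | allylic monoalkyl diazene | N=NC/C1=C/CC[C@]2(C)OC[C@H](C)[C@@H]3C[C@H](OC(=O)CCCCCCC)[C@](C)(O)[C@@H]4[C@H]3[C@@H]2O[C@H]4C1 | intermediate
42 | CNP0286133.1 | C=C1CCC[C@]2(C)OC[C@H](C)[C@@H]3C[C@H](OC(=O)CCCCCCC)[C@](C)(O)[C@@H]4[C@H]3[C@@H]2O[C@H]4C1 | target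

**Step count and risks**

Total step count: 28. Longest linear sequence: 28 steps (1 → 42).

Steps most likely to fail:

1. Step 17 (proposed new method). The C10 enolate may expel the C9 ring oxygen (β-elimination that opens the oxonene) before it is captured, the first bond may form through the C12 enolate, or C14 may not equilibrate to the needed epimer. Fallback with known chemistry, from 20 back to 28: addition of CH2=CHMgBr to oxonene ketone 20 would give the tertiary allylic alcohol F1; dehydration with the Burgess reagent would give the (E)-diene F2; Swern oxidation with loss of the primary silyl group would give the diene aldehyde F3; Wittig reaction with Ph3P=CHCO2Me would give the (E)-enoate F4. Heating F4 in toluene should bring about an exo-selective intramolecular Diels–Alder reaction that builds the cyclohexene and the tetrahydrofuran together and rejoins the route at compound 28.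

2. Step 23. Facial selectivity of the hydroboration at C15 may be poor, because the two ring branches flanking C14 differ only moderately in size.

3. Step 25. Osmylation may not discriminate well enough between the two trisubstituted alkenes (C11=C12 and the oxonene C6=C7). Fallback from 36 back to 39: Bu4NF would give the allylic alcohol F5 and MnO2 the enal F6, whose conjugated double bond is too electron-poor for OsO4; dihydroxylation then gives the enal diol F7 and acylation with octanoyl chloride the enal octanoate F8; reduction of the aldehyde with NaBH4 and CeCl3 (Luche reduction) rejoins the route at compound 39.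

**Further compounds**

F1 | step 17 | tertiary allylic alcohol from vinyl addition to 20 (carbinol epimers) | CC[Si](CC)(CC)OC[C@@H]1O[C@H](CC(C)(O)C=C)C/C(CO[Si](c2ccccc2)(c2ccccc2)C(C)(C)C)=C\CC[C@]1(C)O[Si](CC)(CC)CC
F2 | step 17 | (E)-diene C9–CH=C(CH3)–CH=CH2 | CC[Si](CC)(CC)OC[C@@H]1O[C@H](/C=C(\C)C=C)C/C(CO[Si](c2ccccc2)(c2ccccc2)C(C)(C)C)=C\CC[C@]1(C)O[Si](CC)(CC)CC
F3 | step 17 | diene aldehyde | O=C[C@@H]1O[C@H](/C=C(\C)C=C)C/C(CO[Si](c2ccccc2)(c2ccccc2)C(C)(C)C)=C\CC[C@]1(C)O[Si](CC)(CC)CC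
F4 | step 17 | (E)-enoate triene | COC(=O)/C=C/[C@@H]1O[C@H](/C=C(\C)C=C)C/C(CO[Si](c2ccccc2)(c2ccccc2)C(C)(C)C)=C\CC[C@]1(C)O[Si](CC)(CC)CC
F5 | step 25 | C19 allylic alcohol of the oxepane tetracycle | OC/C1=C/CC[C@]2(C)OC[C@H](C)[C@@H]3CC=C(C)[C@@H]4[C@H]3[C@@H]2O[C@H]4C1
F6 | step 25 | C19 enal | O=C/C1=C/CC[C@]2(C)OC[C@H](C)[C@@H]3CC=C(C)[C@@H]4[C@H]3[C@@H]2O[C@H]4C1
F7 | step 25 | enal C11,C12-diol | O=C/C1=C/CC[C@]2(C)OC[C@H](C)[C@@H]3C[C@H](O)[C@](C)(O)[C@@H]4[C@H]3[C@@H]2O[C@H]4C1
F8 | step 25 | enal C12 octanoate | O=C/C1=C/CC[C@]2(C)OC[C@H](C)[C@@H]3C[C@H](OC(=O)CCCCCCC)[C@](C)(O)[C@@H]4[C@H]3[C@@H]2O[C@H]4C1
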